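**Retrosynthetic overview** (disconnections listed in the order the bonds are made)
1. C4a stereocentre and carbocycle: acetyl chloride 1 and auxiliary amine 2 give chiral acetamide 3; α-angelica lactone 4 (γ-lactone ring bought in) takes up the derived keteniminium ion 5 in a [2+2] addition → iminium 6 → cyclobutanone 7 (cyclobutane formed first).
2. Key step: methyl carbinol 8, then aerobic ring expansion, in which O2 is inserted into a cyclobutane C–C bond via hydroperoxy ketone 9 → 1,2-dioxan-3-ol 10 (1,2-dioxane formed second and last; C7a fixed by cis fusion).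
3. C3 quaternary peroxide carbon: peroxycarbenium ion 11 + allylsilane → allyl peroxide 12.
4. Side chain: allylmagnesium bromide 13 + 1,6-dibromohexane 14 → bromide 15; with 4-bromophenol 16 via zinc reagent 17 → alkenylphenol 18.
5. Union: cross-metathesis of 12 with 18 → alkene 19; diimide reduction → plakortolide S 20.

**Assumptions**
- Core positions are numbered O1, O2, C3, C4, C4a, O5, C6(=O), C7, C7a (furo[3,2-c][1,2]dioxin-6-one); the target is (3S,4aR,7aR).
- The auxiliary enantiomer that gives (1R,5R)-7 in step 2 is chosen by trial; both enantiomers of the amine are commercial.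

**Step 1**
Reactants: 1 acetyl chloride; 2 trans-2,5-dimethylpyrrolidine
Product: 3 1-(trans-2,5-dimethylpyrrolidin-1-yl)ethan-1-one
Conditions: Et3N, CH2Cl2, 0 → 25 °C
Reagents that add atoms: none
Why: Nucleophilic acyl substitution (N-acylation of a secondary amine); the auxiliary stereocentres are untouched.

**Step 2**
Reactants: 3 1-(trans-2,5-dimethylpyrrolidin-1-yl)ethan-1-one (the enantiomer that delivers the drawn configuration of 7); 4 α-angelica lactone (3 equiv)
Product: 7 (1R,5R)-1-methyl-2-oxabicyclo[3.2.0]heptane-3,6-dione, via keteniminium triflate 5 (not isolated), via cyclobutaniminium triflate 6 (not isolated)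
Conditions: Tf2O, 2,6-di-tert-butyl-4-methylpyridine, ClCH2CH2Cl, −20 → 40 °C; then H2O, NaHCO3, 25 °C
Reagents that add atoms: water, O
Why: Proposed new method: an asymmetric keteniminium–enol lactone [2+2] cycloaddition, in which O-triflation of 3 and loss of triflic acid give the C2-symmetric keteniminium ion 5, the nucleophilic CH= carbon of the enol lactone attacks its central carbon, the acyloxy-stabilised tertiary cation is closed by the enamine carbon to iminium 6 (so the new C=O sits on the former CH carbon and the fusion can only be cis), and hydrolysis releases 7 and the auxiliary, with the oxygenated quaternary centre (later C4a) set by the alkene face that avoids the methyl group flanking the iminium carbon; the closest known reaction type is the Ghosez keteniminium–olefin [2+2] cycloaddition with chiral pyrrolidine auxiliaries on simple hydrocarbon alkenes, which has not been shown on an enol lactone or for an O-substituted quaternary stereocentre.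

**Step 3**
Reactants: 7 (1R,5R)-1-methyl-2-oxabicyclo[3.2.0]heptane-3,6-dione
Product: 8 (1R,5S,6S)-6-hydroxy-1,6-dimethyl-2-oxabicyclo[3.2.0]heptan-3-one
Conditions: MeMgBr, CeCl3, THF, −78 °C; AcOH quench at −78 °C
Reagents that add atoms: methylmagnesium bromide, C[Mg]Br
Why: Imamoto organocerium 1,2-addition to the strained cyclobutanone outruns attack on the lactone and enolisation/E1cB loss of the β-acyloxy group; convex-face attack should give mainly the endo alcohol, but C6 becomes a ketone in step 4 so its configuration is irrelevant, and the cold acidic quench prevents acyl transfer to the new alkoxide (the endo epimer is the lactone of a meso diol acid, so transfer would racemise it).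

**Step 4 (key ring expansion)**
Reactants: 8 (1R,5S,6S)-6-hydroxy-1,6-dimethyl-2-oxabicyclo[3.2.0]heptan-3-one
Product: 10 (4aR,7aR)-3-hydroxy-3,4a-dimethyltetrahydro-3H-furo[3,2-c][1,2]dioxin-6(4H)-one, via hydroperoxy ketone 9 (not isolated)
Conditions: Co(acac)2 (20 mol%), O2 (1 atm), MeCN, 40 °C
Reagents that add atoms: dioxygen, O=O
Why: Cobalt-catalysed aerobic oxidative ring expansion of a tertiary cyclobutanol, in which the alkoxy radical undergoes strain-releasing β-scission toward the more substituted ring-fusion carbon, the secondary radical traps O2, and hydroperoxide 9 adds to the new methyl ketone, so O2 is inserted into the former C5–C6 bond; the old C5 centre is erased and re-set as C7a because only the hydroperoxide cis to the acetonyl arm can close (cis fusion), the trans epimer being removed on silica, and C3 is a hemiketal (anomers).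

**Step 5**
Reactants: 10 (4aR,7aR)-3-hydroxy-3,4a-dimethyltetrahydro-3H-furo[3,2-c][1,2]dioxin-6(4H)-one
Product: 12 (3S,4aR,7aR)-3,4a-dimethyl-3-(prop-2-en-1-yl)tetrahydro-3H-furo[3,2-c][1,2]dioxin-6(4H)-one, via peroxycarbenium triflate 11 (not isolated)
Conditions: allylSiMe3 (5 equiv), TMSOTf, CH2Cl2, −78 → −40 °C
Reagents that add atoms: allyltrimethylsilane, C=CC[Si](C)(C)C
Why: Sakurai-type allylation of a peroxycarbenium ion (the O–O bond survives Lewis-acid ionisation at low temperature); 11 should react through the half-chair with the C4a–O bond pseudoaxial and the C4a methyl pseudoequatorial, and axial attack via a chair-like transition state syn to that oxygen (the other chair-like path needs a syn-axial clash with the C4a methyl) puts the allyl group cis to the lactone oxygen, which is the 3S configuration; any minor C3 epimer is separated.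

**Step 6**
Reactants: 13 allylmagnesium bromide; 14 1,6-dibromohexane (3 equiv)
Product: 15 9-bromonon-1-ene
Conditions: Li2CuCl4 (2 mol%), THF, 0 °C
Reagents that add atoms: none
Why: Copper-catalysed Kochi sp3–sp3 coupling of a Grignard reagent with a primary bromide; excess dibromide suppresses double substitution and is recovered by distillation.

**Step 7**
Reactants: 15 9-bromonon-1-ene; 16 4-bromophenol
Product: 18 4-(non-8-en-1-yl)phenol, via non-8-enylzinc bromide 17 (not isolated)
Conditions: Zn dust, LiCl, THF, 50 °C; then 16, Pd(OAc)2 (2 mol%), SPhos (4 mol%), THF, 25 °C, slow addition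
Reagents that add atoms: none
Why: LiCl-promoted zinc insertion then Negishi coupling; alkylzinc halides added slowly are not protonated competitively by the phenol, so no protecting group is needed.

**Step 8**
Reactants: 12 (3S,4aR,7aR)-3,4a-dimethyl-3-(prop-2-en-1-yl)tetrahydro-3H-furo[3,2-c][1,2]dioxin-6(4H)-one; 18 4-(non-8-en-1-yl)phenol (3 equiv)
Product: 19 (3S,4aR,7aR)-3-[(2E)-10-(4-hydroxyphenyl)dec-2-en-1-yl]-3,4a-dimethyltetrahydro-3H-furo[3,2-c][1,2]dioxin-6(4H)-one
Conditions: second-generation Hoveyda–Grubbs catalyst [RuCl2(H2IMes)(=CH–C6H4-2-OiPr)] (5 mol%), CH2Cl2, 40 °C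
Reagents that add atoms: none
Why: Olefin cross-metathesis of two unhindered terminal alkenes driven by loss of ethene; ruthenium carbenes tolerate dialkyl peroxides, lactones and free phenols, and the E/Z ratio is irrelevant.

**Step 9**
Reactants: 19 (3S,4aR,7aR)-3-[(2E)-10-(4-hydroxyphenyl)dec-2-en-1-yl]-3,4a-dimethyltetrahydro-3H-furo[3,2-c][1,2]dioxin-6(4H)-one
Product: 20 plakortolide S
Conditions: KO2CN=NCO2K (excess), AcOH, CH2Cl2/MeOH, 0 → 25 °C
Reagents that add atoms: none
Why: Diimide reduction (concerted syn transfer of H2 to the C=C bond) leaves the O–O bond, lactone and arene untouched, unlike metal-catalysed hydrogenation.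

**Compound list**
1 | acetyl chloride | CC(Cl)=O | starting material
2 | trans-2,5-dimethylpyrrolidine (recoverable auxiliary, one enantiomer; its hand is not drawn here or in 3, 5 and 6) | CC1CCC(C)N1 | starting material
3 | 1-(trans-2,5-dimethylpyrrolidin-1-yl)ethan-1-one | CC(=O)N1C(C)CCC1C | intermediate
4 | α-angelica lactone, 5-methylfuran-2(3H)-one | CC1=CCC(=O)O1 | starting material
5 | keteniminium triflate: trans-1-ethenylidene-2,5-dimethylpyrrolidinium triflate | C=C=[N+]1C(C)CCC1C.[O-]S(=O)(=O)C(F)(F)F | intermediate (not isolated)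
6 | cyclobutaniminium triflate: iminium of ketone 7 with amine 2 at C6, ring stereocentres as in 7 | CC1CCC(C)[N+]1=C1C[C@@]2(C)OC(=O)C[C@@H]12.[O-]S(=O)(=O)C(F)(F)F | intermediate (not isolated)
7 | (1R,5R)-1-methyl-2-oxabicyclo[3.2.0]heptane-3,6-dione (cis-fused) | O=C1C[C@@]2(C)OC(=O)C[C@@H]12 | intermediate
8 | (1R,5S,6S)-6-hydroxy-1,6-dimethyl-2-oxabicyclo[3.2.0]heptan-3-one (endo-OH epimer shown; the 6R epimer reacts alike) | C[C@]1(O)C[C@@]2(C)OC(=O)C[C@@H]12 | intermediate
9 | (4R,5R)-4-hydroperoxy-5-methyl-5-(2-oxopropyl)oxolan-2-one | CC(=O)C[C@@]1(C)OC(=O)C[C@H]1OO | intermediate (not isolated)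
10 | (4aR,7aR)-3-hydroxy-3,4a-dimethyltetrahydro-3H-furo[3,2-c][1,2]dioxin-6(4H)-one (cis-fused, C3 anomers) | CC1(O)C[C@@]2(C)OC(=O)C[C@H]2OO1 | intermediate
11 | peroxycarbenium triflate: C3 cation of 10 after loss of hydroxide, C3=O2 oxocarbenium form | CC1=[O+]O[C@@H]2CC(=O)O[C@]2(C)C1.[O-]S(=O)(=O)C(F)(F)F | intermediate (not isolated)
12 | (3S,4aR,7aR)-3,4a-dimethyl-3-(prop-2-en-1-yl)tetrahydro-3H-furo[3,2-c][1,2]dioxin-6(4H)-one | C[C@]1(CC=C)C[C@@]2(C)OC(=O)C[C@H]2OO1 | intermediate
13 | allylmagnesium bromide | C=CC[Mg]Br | starting material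
14 | 1,6-dibromohexane | BrCCCCCCBr | starting material
15 | 9-bromonon-1-ene | C=CCCCCCCCBr | intermediate
16 | 4-bromophenol | Oc1ccc(Br)cc1 | starting material
17 | non-8-en-1-ylzinc bromide | C=CCCCCCCC[Zn]Br | intermediate (not isolated)
18 | 4-(non-8-en-1-yl)phenol | C=CCCCCCCCc1ccc(O)cc1 | intermediate
19 | (3S,4aR,7aR)-3-[(2E)-10-(4-hydroxyphenyl)dec-2-en-1-yl]-3,4a-dimethyltetrahydro-3H-furo[3,2-c][1,2]dioxin-6(4H)-one (E shown, Z also formed) | C[C@]1(C/C=C/CCCCCCCc2ccc(O)cc2)C[C@@]2(C)OC(=O)C[C@H]2OO1 | intermediate
20 | plakortolide S, (3S,4aR,7aR)-3-[10-(4-hydroxyphenyl)decyl]-3,4a-dimethyltetrahydro-3H-furo[3,2-c][1,2]dioxin-6(4H)-one | C[C@]1(CCCCCCCCCCc2ccc(O)cc2)C[C@@]2(C)OC(=O)C[C@H]2OO1 | target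

**Step count and risks**
Total: 9 steps. Longest linear sequence: 7 steps (1, 2, 3, 4, 5, 8, 9).

Step 2 (the proposed new step). The keteniminium ion may give open-chain acylation products instead of the cyclobutane, the enol lactone may isomerise to the butenolide, or the auxiliary may give low ee. The fallback uses only known chemistry and sets out from 4: [2+2] cycloaddition with dichloroketene (Cl3CCOCl, Zn–Cu couple, Et2O) gives racemic 7,7-dichloro-1-methyl-2-oxabicyclo[3.2.0]heptane-3,6-dione F1; reductive dechlorination (Zn, AcOH, 25 °C) gives racemic 1-methyl-2-oxabicyclo[3.2.0]heptane-3,6-dione F2; the enantiomers are separated by preparative chromatography on a chiral stationary phase, and the (1R,5R) enantiomer is 7, where the route is rejoined.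

Step 4. The carbon radical can take up O2 on either face and only the cis hydroperoxide closes, so the yield may be low, and cobalt may degrade the open hydroperoxide. The fallback sets out from 8 and replaces the O2 insertion by a polar peroxide synthesis: silver-catalysed radical ring-opening chlorination (AgNO3 cat., K2S2O8, N-chlorosuccinimide) gives (5R)-4-chloro-5-methyl-5-(2-oxopropyl)oxolan-2-one F3; Et3N eliminates HCl to the butenolide (5R)-5-methyl-5-(2-oxopropyl)furan-2(5H)-one F4; urea–H2O2 with Et2NH in CF3CH2OH forms the hydroperoxy hemiketal of the methyl ketone, which closes by intramolecular oxa-Michael addition to the butenolide with cis fusion and comes back to the route at 10.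

Step 5. The facial selectivity at C3 rests on a conformational model, and the Lewis acid may fragment the peroxide. The fallback sets out from 8 and builds the C3 carbon substituents before the peroxide ring: 8 is taken to the butenolide (5R)-5-methyl-5-(2-oxopropyl)furan-2(5H)-one F4 as described for step 4; Barbier allylation of the ketone (allyl bromide, In powder, THF/H2O) gives (5R)-5-(2-hydroxy-2-methylpent-4-en-1-yl)-5-methylfuran-2(5H)-one F5; acid-catalysed perhydrolysis (50% H2O2, cat. H2SO4, 0 °C) gives the tertiary hydroperoxide (5R)-5-(2-hydroperoxy-2-methylpent-4-en-1-yl)-5-methylfuran-2(5H)-one F6; Et2NH in CF3CH2OH closes the dioxane by intramolecular oxa-Michael addition to give 12 together with its C3 epimer (3R,4aR,7aR)-3,4a-dimethyl-3-(prop-2-en-1-yl)tetrahydro-3H-furo[3,2-c][1,2]dioxin-6(4H)-one F7 (about 1:1, separated by chromatography); the route is rejoined at 12.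

**Further compounds**
F1 | step 2 | racemic 7,7-dichloro-1-methyl-2-oxabicyclo[3.2.0]heptane-3,6-dione (cis-fused) | O=C1C(Cl)(Cl)C2(C)OC(=O)CC12
F2 | step 2 | racemic 1-methyl-2-oxabicyclo[3.2.0]heptane-3,6-dione (cis-fused) | O=C1CC2(C)OC(=O)CC12
F3 | step 4 | (5R)-4-chloro-5-methyl-5-(2-oxopropyl)oxolan-2-one (both C4 epimers) | CC(=O)C[C@@]1(C)OC(=O)CC1Cl
F4 | step 4 | (5R)-5-methyl-5-(2-oxopropyl)furan-2(5H)-one | CC(=O)C[C@@]1(C)OC(=O)C=C1
F5 | step 5 | (5R)-5-(2-hydroxy-2-methylpent-4-en-1-yl)-5-methylfuran-2(5H)-one (both carbinol epimers) | C=CCC(C)(O)C[C@@]1(C)OC(=O)C=C1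
F6 | step 5 | (5R)-5-(2-hydroperoxy-2-methylpent-4-en-1-yl)-5-methylfuran-2(5H)-one (both epimers) | C=CCC(C)(OO)C[C@@]1(C)OC(=O)C=C1
F7 | step 5 | (3R,4aR,7aR)-3,4a-dimethyl-3-(prop-2-en-1-yl)tetrahydro-3H-furo[3,2-c][1,2]dioxin-6(4H)-one | C[C@@]1(CC=C)C[C@@]2(C)OC(=O)C[C@H]2OO1
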